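The route rests on cutting ring C at C2–C3 and O1–C2. The C2(aryl)–C3(OH)–C4(=O) triad of the pyranone is a dehydrated cross-benzoin. C2 was the formyl carbon of the B-ring aldehyde. C3 was the formyl carbon of an A-ring arylglyoxal whose ketone is already C4. One carbene-catalysed operation couples both halves at the flavonol oxidation level. The ortho phenol of ring A (future O1) then closes ring C with loss of water. The chalcone epoxide pathway, which the 5-OMe group diverts to aurones, is never entered. The precursors are a 7-O-benzyl 2-hydroxyarylglyoxal and a 4-methoxybenzaldehyde already bearing the Roche-ester-derived (S) side chain at C3'.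

Key step: step 9

Assumption: glyoxal 6 is drawn and counted as the open keto aldehyde; its hydrate and its five-membered lactol are treated as resting forms of the same compound.

Step 1
Reactants: 1 2',4'-dihydroxy-6'-methoxyacetophenone
Product: 2 4'-benzyloxy-2'-hydroxy-6'-methoxyacetophenone
Conditions: BnBr (1.05 equiv), K2CO3 (1.1 equiv), acetone, reflux
Reagents that add atoms: benzyl bromide, BrCc1ccccc1
Why: Williamson etherification in which the 2'-OH is held in a hydrogen bond to the acetyl carbonyl and stays protonated under carbonate, so only the more acidic, free 4'-OH should be alkylated.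

Step 2
Reactants: 2 4'-benzyloxy-2'-hydroxy-6'-methoxyacetophenone
Product: 4 4'-benzyloxy-2',5'-dihydroxy-6'-methoxyacetophenone, via potassium aryl sulfate 3 (not isolated)
Conditions: K2S2O8 (1.1 equiv), KOH (5 equiv), H2O/pyridine, N2, 0 °C to rt; HCl to pH 4, extract unreacted 2; aqueous phase made 2 M in HCl, 75 °C
Reagents that add atoms: potassium peroxodisulfate, [K+].[K+].[O-]S(=O)(=O)OOS(=O)(=O)[O-]
Why: Elbs persulfate oxidation, in which the phenolate attacks the peroxide oxygen through the carbon para to O-2' (C5', the only para site, so the regiochemistry is unambiguous), the water-soluble sulfate 3 is separated from recyclable 2 by extraction, and warm dilute acid cleaves its S–O bond without touching the benzyl ether.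

Step 3
Reactants: 4 4'-benzyloxy-2',5'-dihydroxy-6'-methoxyacetophenone
Product: 5 4'-benzyloxy-2'-hydroxy-5',6'-dimethoxyacetophenone
Conditions: MeI (1.1 equiv), K2CO3 (1.1 equiv), acetone, N2, reflux
Reagents that add atoms: methyl iodide, CI
Why: Selective Williamson methylation in which only the non-chelated 5'-OH reacts with one equivalent of MeI, the carbonyl-bonded 2'-OH (future O1) is kept free, and nitrogen protects the hydroquinone from air oxidation.

Step 4
Reactants: 5 4'-benzyloxy-2'-hydroxy-5',6'-dimethoxyacetophenone
Product: 6 2-(4-benzyloxy-2-hydroxy-5,6-dimethoxyphenyl)-2-oxoacetaldehyde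
Conditions: SeO2 (1.2 equiv), 1,4-dioxane/H2O (20:1), 90 °C; filtration through Celite and a short silica plug; azeotropic drying with toluene
Reagents that add atoms: selenium dioxide, O=[Se]=O
Why: Riley oxidation through the enol of the aryl methyl ketone, which stops at the non-enolisable keto aldehyde and tolerates aryl ethers, benzyl ethers and a chelated phenol, and whose hydrate is dried azeotropically because water would divert the carbene step.

Step 5
Reactants: 7 methyl (R)-3-hydroxy-2-methylpropanoate (Roche ester)
Product: 8 methyl (R)-3-benzyloxy-2-methylpropanoate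
Conditions: benzyl 2,2,2-trichloroacetimidate (1.3 equiv), TfOH (5 mol %), CH2Cl2/cyclohexane, 0 °C to rt
Reagents that add atoms: benzyl 2,2,2-trichloroacetimidate, N=C(OCc1ccccc1)C(Cl)(Cl)Cl
Why: Acid-catalysed benzyl transfer from the imidate needs no base, so neither epimerisation at the ester α-carbon nor β-elimination of the β-oxygenated ester can occur and the (R) centre is retained.

Step 6
Reactants: 8 methyl (R)-3-benzyloxy-2-methylpropanoate
Product: 9 (R)-3-benzyloxy-2-methylpropanal
Conditions: DIBAL-H (1.1 equiv), CH2Cl2, −78 °C; aq Rochelle salt work-up; crude product used at once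
Reagents that add atoms: none
Why: Partial ester reduction in which the aluminium hemiacetal, stabilised at −78 °C by the β-benzyloxy oxygen, collapses to the aldehyde only on the near-neutral tartrate work-up, and immediate use limits enolisation of the α-stereocentre.

Step 7
Reactants: 9 (R)-3-benzyloxy-2-methylpropanal
Product: 10 benzyl (S)-2-methylbut-3-enyl ether
Conditions: Ph3PCH3Br (1.5 equiv), KHMDS (1.4 equiv), THF, 0 °C; then 9, −78 °C to 0 °C
Reagents that add atoms: methyltriphenylphosphonium bromide, C[P+](c1ccccc1)(c1ccccc1)c1ccccc1.[Br-]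
Why: Wittig methylenation with a lithium-free ylide made with a deficit of base, so no free amide remains and fast addition in the cold outruns enolisation, while the descriptor changes from R to S only because vinyl ranks below CH2OBn and no bond at the centre is touched.

Step 8
Reactants: 10 benzyl (S)-2-methylbut-3-enyl ether; 11 3-bromo-4-methoxybenzaldehyde
Product: 13 3-[(S)-4-benzyloxy-3-methylbutyl]-4-methoxybenzaldehyde, via B-alkyl-9-BBN borane 12 (not isolated)
Conditions: 10 (1.25 equiv), 9-BBN-H (1.2 equiv), THF, 0 °C to rt; then 3 M aq K3PO4, then 11 (1.0 equiv), PdCl2(dppf)·CH2Cl2 (5 mol %), DMF, 50 °C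
Reagents that add atoms: 9-borabicyclo[3.3.1]nonane, C1CC2CCCC(C1)B2 (its boron cage stays only in 12; product 13 keeps one hydrogen)
Why: Terminal hydroboration of the monosubstituted alkene followed by B-alkyl Suzuki–Miyaura coupling, in which the slight excess of alkene leaves no B–H, the aqueous phosphate turns the borane into its borate before the bromide arrives so the formyl group needs no acetal, and dppf suppresses β-hydride elimination.

Step 9
Reactants: 6 2-(4-benzyloxy-2-hydroxy-5,6-dimethoxyphenyl)-2-oxoacetaldehyde; 13 3-[(S)-4-benzyloxy-3-methylbutyl]-4-methoxybenzaldehyde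
Product: 16 7-benzyloxy-2-{3-[(S)-4-benzyloxy-3-methylbutyl]-4-methoxyphenyl}-3-hydroxy-5,6-dimethoxy-4H-chromen-4-one, via 2-hydroxy-1,3-dione adduct 14 (not isolated), via 2,3-dihydroxyflavanone hemiketal 15 (not isolated)
Conditions: 13 (1.3 equiv), 2-(pentafluorophenyl)-6,7-dihydro-5H-pyrrolo[2,1-c][1,2,4]triazol-2-ium BF4 (20 mol %), i-Pr2NEt (0.5 equiv), dry THF, Ar, 40 °C, 6 added by syringe pump over several hours; then TsOH·H2O (1.5 equiv), 55 °C, same flask
Reagents that add atoms: none
Why: Proposed new method: the triazolylidene adds to the formyl group of 13 and proton transfer gives the catalyst-bound Breslow enaminol, whose nucleophilic carbon attacks the very electrophilic, non-enolisable CHO of 6 (C2–C3 bond) and releases the carbene, leaving hydroxy-dione 14 already at the flavonol oxidation level. The 2'-OH then adds to the new B-ring ketone in a 6-exo-trig closure (O1–C2 bond) to hemiketal 15, and TsOH ionises the anomeric OH and removes H-3, with formation of the aromatic 4-pyranone driving the loss of water. The closest known reaction types are the chemoselective NHC cross-benzoin of aromatic aldehydes with α-keto esters and related activated carbonyl acceptors and the acid cyclodehydration of 2-oxygenated 1-(2-hydroxyaryl)-3-arylpropane-1,3-diones from Baker–Venkataraman chemistry, and the untested element is an arylglyoxal CHO bearing a free ortho phenol as acceptor. The carbinol centre of 14 and the two centres of 15 form without control and are erased on dehydration, so an achiral catalyst suffices and the remote side-chain centre is not involved. Cross- over homo-coupling is required and is secured because 13 is pre-equilibrated with the carbene while 6 is fed slowly, the homo-benzoin of a p-alkoxybenzaldehyde is slow and reversible, the reverse-polarity adduct is only the α-ketol tautomer of 14 and reaches it through the shared enediol, and capture as 15 withdraws the cross product from these equilibria. The dry aprotic medium, the sub-stoichiometric weak base and argon are chosen to close off hydrolysis of a glyoxal-derived acyl azolium (internal redox to a mandelate), base-induced isomerisation of the lactol form of 6, and autoxidation of the reductone-like 14.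

Step 10
Reactants: 16 7-benzyloxy-2-{3-[(S)-4-benzyloxy-3-methylbutyl]-4-methoxyphenyl}-3-hydroxy-5,6-dimethoxy-4H-chromen-4-one
Product: 17 3,7-dihydroxy-2-{3-[(S)-4-hydroxy-3-methylbutyl]-4-methoxyphenyl}-5,6-dimethoxy-4H-chromen-4-one (CNP0267774.1)
Conditions: H2 (1 atm), 10% Pd/C, EtOAc/MeOH, rt
Reagents that add atoms: none
Why: Catalytic hydrogenolysis removes the aryl and the alkyl benzyl ether in one operation, while the C2=C3 bond of the aromatic 3-hydroxypyranone, the three methyl ethers and the side-chain stereocentre are untouched under these mild conditions.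

Compound list
1 | 2',4'-dihydroxy-6'-methoxyacetophenone | CC(=O)c1c(O)cc(O)cc1OC | starting material
2 | 4'-benzyloxy-2'-hydroxy-6'-methoxyacetophenone | CC(=O)c1c(O)cc(OCc2ccccc2)cc1OC | intermediate
3 | potassium 3-acetyl-6-benzyloxy-4-hydroxy-2-methoxyphenyl sulfate | CC(=O)c1c(O)cc(OCc2ccccc2)c(OS(=O)(=O)[O-])c1OC.[K+] | intermediate
4 | 4'-benzyloxy-2',5'-dihydroxy-6'-methoxyacetophenone | CC(=O)c1c(O)cc(OCc2ccccc2)c(O)c1OC | intermediate
5 | 4'-benzyloxy-2'-hydroxy-5',6'-dimethoxyacetophenone | CC(=O)c1c(O)cc(OCc2ccccc2)c(OC)c1OC | intermediate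
6 | 2-(4-benzyloxy-2-hydroxy-5,6-dimethoxyphenyl)-2-oxoacetaldehyde | O=CC(=O)c1c(O)cc(OCc2ccccc2)c(OC)c1OC | intermediate
7 | methyl (R)-3-hydroxy-2-methylpropanoate | COC(=O)[C@H](C)CO | starting material
8 | methyl (R)-3-benzyloxy-2-methylpropanoate | COC(=O)[C@H](C)COCc1ccccc1 | intermediate
9 | (R)-3-benzyloxy-2-methylpropanal | O=C[C@H](C)COCc1ccccc1 | intermediate
10 | benzyl (S)-2-methylbut-3-enyl ether | C=C[C@H](C)COCc1ccccc1 | intermediate
11 | 3-bromo-4-methoxybenzaldehyde | COc1ccc(C=O)cc1Br | starting material
12 | 9-[(S)-4-benzyloxy-3-methylbutyl]-9-borabicyclo[3.3.1]nonane | C1CC2CCCC(C1)B2CC[C@H](C)COCc1ccccc1 | intermediate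
13 | 3-[(S)-4-benzyloxy-3-methylbutyl]-4-methoxybenzaldehyde | COc1ccc(C=O)cc1CC[C@H](C)COCc1ccccc1 | intermediate
14 | 1-(4-benzyloxy-2-hydroxy-5,6-dimethoxyphenyl)-3-{3-[(S)-4-benzyloxy-3-methylbutyl]-4-methoxyphenyl}-2-hydroxypropane-1,3-dione (both epimers at C2) | COc1ccc(C(=O)C(O)C(=O)c2c(O)cc(OCc3ccccc3)c(OC)c2OC)cc1CC[C@H](C)COCc1ccccc1 | intermediate
15 | 7-benzyloxy-2-{3-[(S)-4-benzyloxy-3-methylbutyl]-4-methoxyphenyl}-2,3-dihydroxy-5,6-dimethoxychroman-4-one (diastereomers at C2 and C3) | COc1ccc(C2(O)Oc3cc(OCc4ccccc4)c(OC)c(OC)c3C(=O)C2O)cc1CC[C@H](C)COCc1ccccc1 | intermediate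
16 | 7-benzyloxy-2-{3-[(S)-4-benzyloxy-3-methylbutyl]-4-methoxyphenyl}-3-hydroxy-5,6-dimethoxy-4H-chromen-4-one | COc1ccc(-c2oc3cc(OCc4ccccc4)c(OC)c(OC)c3c(=O)c2O)cc1CC[C@H](C)COCc1ccccc1 | intermediate
17 | 3,7-dihydroxy-2-{3-[(S)-4-hydroxy-3-methylbutyl]-4-methoxyphenyl}-5,6-dimethoxy-4H-chromen-4-one (CNP0267774.1) | COc1ccc(-c2oc3cc(O)c(OC)c(OC)c3c(=O)c2O)cc1CC[C@H](C)CO | target

Total step count: 10.

Longest linear sequence: 6 steps (1–4, 9, 10). The branch 5–8, 9, 10 is equally long.

Steps most likely to fail

**First, step 9.**
- The carbene may be captured preferentially by the more electrophilic glyoxal. It could then be drained by internal redox to an acyl azolium that lactonises onto the ortho phenol.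
- The amine may isomerise the lactol form of 6 to the same lactone.
- Closure may take the five-membered mode.
- The fallback uses known chemistry only. It sets out from 5 and 13 and returns to the route at 16.
- Claisen–Schmidt condensation (KOH, EtOH, rt) should give the (E)-2'-hydroxychalcone F1.
- Catalytic I2 in DMSO at 120 °C should cyclise and dehydrogenate it to the flavone F2.
- DMDO (acetone/CH2Cl2, 0 °C) should epoxidise the C2=C3 enol ether bond to the flavone 2,3-epoxide F3. A trace of TsOH opens and tautomerises it to 16.
- The C3 oxygen is thus added only after ring C exists, so aurone formation cannot occur.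

**Second, step 4.**
- Electrophilic selenium may attack the electron-rich ring at C3'.
- Oxidation may run on to the arylglyoxylic acid.
- Selenium residues carried forward may deactivate the carbene and later the palladium.
- The fallback sets out from 5 and returns at 6.
- Heterogeneous side-chain bromination with CuBr2 in refluxing EtOAc/CHCl3 favours the ketone enol over the ring of hydroxyacetophenones. It should give the phenacyl bromide F4.
- Kornblum oxidation in dry DMSO at rt then gives 6. No base is added, so the phenol does not displace bromide to form a coumaranone.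

**Third, step 2.**
- Conversion may stay low.
- The phenolate may undergo oxidative polymerisation.
- The benzyl group may be partly lost during the acid hydrolysis.
- The fallback sets out from 2 and returns at 4.
- Teuber oxidation with Fremy's salt (KH2PO4 buffer, acetone/H2O, rt) should take the para-unsubstituted phenol to the acetylbenzoquinone F5.
- F5 is reduced directly with aqueous Na2S2O4 to hydroquinone 4.

Further compounds
F1 | step 9 | (E)-1-(4-benzyloxy-2-hydroxy-5,6-dimethoxyphenyl)-3-{3-[(S)-4-benzyloxy-3-methylbutyl]-4-methoxyphenyl}prop-2-en-1-one | COc1ccc(/C=C/C(=O)c2c(O)cc(OCc3ccccc3)c(OC)c2OC)cc1CC[C@H](C)COCc1ccccc1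
F2 | step 9 | 7-benzyloxy-2-{3-[(S)-4-benzyloxy-3-methylbutyl]-4-methoxyphenyl}-5,6-dimethoxy-4H-chromen-4-one | COc1ccc(-c2cc(=O)c3c(OC)c(OC)c(OCc4ccccc4)cc3o2)cc1CC[C@H](C)COCc1ccccc1
F3 | step 9 | 2,3-epoxide of flavone F2 (diastereomers at C2 and C3) | COc1ccc(C23Oc4cc(OCc5ccccc5)c(OC)c(OC)c4C(=O)C2O3)cc1CC[C@H](C)COCc1ccccc1
F4 | step 4 | 1-(4-benzyloxy-2-hydroxy-5,6-dimethoxyphenyl)-2-bromoethanone | O=C(CBr)c1c(O)cc(OCc2ccccc2)c(OC)c1OC
F5 | step 2 | 2-acetyl-5-benzyloxy-3-methoxycyclohexa-2,5-diene-1,4-dione | CC(=O)C1=C(OC)C(=O)C(OCc2ccccc2)=CC1=O
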